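**Retrosynthetic overview**

- The quaternary carbon is disconnected last (C–C): the target comes from a tertiary β-bromo trifluoroacetate and an (E)-2-chlorovinylsilane, with the bromine relaying the configuration (retention).
- The vicinal Cl/Br pair comes from anti, Markovnikov addition of BrCl to the remaining ring double bond.
- The other C–Br bond comes from SN2 opening of a trisubstituted epoxide by bromide; the epoxide oxygen stays on the tertiary carbon as the later leaving group.
- The epoxide (two C–O bonds) comes from a desymmetrising asymmetric epoxidation of achiral 1,5-dimethylcyclohexa-1,4-diene, the stereo-defining event of the route; the diene comes from m-xylene by Birch reduction.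
- Rings: the only ring of the target, the cyclohexane, is carried through from m-xylene and no carbocycle is built; the oxirane (step 2) and the bromonium ring (step 6) are transient.

Assumption: the D-fructose-derived ketone epoxidises this 1-methylcyclohexene-type double bond with the same facial sense as 1-phenylcyclohexene (which gives the (R,R)-oxide); if the sense proves opposite, the L-fructose-derived enantiomer of the ketone is used and nothing else changes.

**Step 1**
Reactants: 1 m-xylene (1,3-dimethylbenzene)
Product: 2 1,5-dimethylcyclohexa-1,4-diene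
Conditions: Li, NH3 (l), t-BuOH, THF, −78 → −33 °C
Reagents that add atoms: none
Why: Birch reduction: the radical anion is protonated at the two unsubstituted, mutually para ring positions, so both methyl groups stay on the remaining double bonds and the achiral skipped diene results; no stereocentre is formed.

**Step 2**
Reactants: 2 1,5-dimethylcyclohexa-1,4-diene
Product: 3 (1S,6R)-1,3-dimethyl-7-oxabicyclo[4.1.0]hept-3-ene
Conditions: 1,2:4,5-di-O-isopropylidene-β-D-erythro-2,3-hexodiulo-2,6-pyranose (30 mol %), Oxone (2KHSO5·KHSO4·K2SO4; 1.0 equiv KHSO5), K2CO3, Bu4NHSO4 (cat.), MeCN–CH2(OMe)2 / aq. Na2B4O7 buffer (pH 10.5), 0 °C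
Reagents that add atoms: potassium peroxymonosulfate KHSO5 (in Oxone), [K+].[O-]S(=O)(=O)OO
Why: Shi asymmetric epoxidation: the chiral dioxirane formed in situ delivers oxygen through a spiro transition state to one face of one of the two homotopic trisubstituted double bonds, which creates both C–O bonds and both stereocentres (1S,6R) at once.

**Step 3**
Reactants: 3 (1S,6R)-1,3-dimethyl-7-oxabicyclo[4.1.0]hept-3-ene
Product: 5 (1S,6S)-6-bromo-1,3-dimethylcyclohex-3-en-1-yl 2,2,2-trifluoroacetate, via lithium bromo-alkoxide 4 (not isolated)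
Conditions: Li2NiBr4 (0.4 M in THF, 1.5 equiv), 0 → 20 °C; then pyridine, (CF3CO)2O, −20 → 0 °C
Reagents that add atoms: dilithium tetrabromonickelate Li2NiBr4, [Li+].[Li+].[Ni+2].[Br-].[Br-].[Br-].[Br-]; trifluoroacetic anhydride, O=C(OC(=O)C(F)(F)F)C(F)(F)F
Why: SN2 epoxide opening then O-acylation: the soft bromide of Li2NiBr4 attacks the less substituted oxirane carbon with inversion (trans-diaxial opening), which sets the C–Br centre anti to the untouched tertiary C–O bond, and the resulting tertiary alkoxide is trapped by the anhydride.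

**Step 4**
Reactants: 5 (1S,6S)-6-bromo-1,3-dimethylcyclohex-3-en-1-yl 2,2,2-trifluoroacetate
Product: 6 (1S,2S,4S,5S)-2,4-dibromo-5-chloro-1,5-dimethylcyclohexyl 2,2,2-trifluoroacetate
Conditions: N-bromosuccinimide, HCl (2 M in Et2O), CH2Cl2, −78 °C
Reagents that add atoms: N-bromosuccinimide, O=C1CCC(=O)N1Br; hydrogen chloride, Cl
Why: Electrophilic anti bromochlorination (BrCl formed in situ): chloride opens the bromonium ion at the tertiary carbon (Markovnikov) in the trans-diaxial Fürst–Plattner sense, and the pathway shown is preferred because the other one needs a bromonium ion syn-axial to the existing C–Br bond and chloride attack syn-axial to the ester oxygen, so Cl ends on the face opposite to the ester and Br trans to Cl; the electron-poor trifluoroacetate does not act as a neighbouring group.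

**Step 5**
Reactants: 7 ethynyltrimethylsilane
Product: 9 (E)-(2-chloroethenyl)trimethylsilane, via alkenylzirconocene chloride 8 (not isolated)
Conditions: Cp2Zr(H)Cl, THF, 25 °C; then N-chlorosuccinimide, 0 °C
Reagents that add atoms: N-chlorosuccinimide, O=C1CCC(=O)N1Cl
Why: Hydrozirconation–halogenation: syn addition of Zr–H puts zirconium on the terminal alkyne carbon and N-chlorosuccinimide cleaves the C–Zr bond with retention, which fixes the E geometry.

**Step 6**
Reactants: 6 (1S,2S,4S,5S)-2,4-dibromo-5-chloro-1,5-dimethylcyclohexyl 2,2,2-trifluoroacetate; 9 (E)-(2-chloroethenyl)trimethylsilane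
Product: 11 (1S,2S,4S,5R)-2,4-dibromo-1-chloro-5-[(E)-2-chloroethenyl]-1,5-dimethylcyclohexane, via bromonium triflate 10 (not isolated)
Conditions: 9 (3 equiv), Me3SiOSO2CF3 (20 mol %), CH2Cl2, −78 → −20 °C
Reagents that add atoms: none
Why: Proposed new method: Me3SiOSO2CF3 silylates the trifluoroacetate carbonyl and the anti-periplanar neighbouring bromine expels the silyl ester from the tertiary carbon to give the enantiopure bromonium triflate 10 (the oxophilic silyl triflate leaves the tertiary C–Cl bond alone), the silicon-bearing carbon of 9 then attacks the more substituted bromonium carbon anti to bromine to give a β-silyl, α-chloro-stabilised cation that loses Me3Si+ to triflate (catalyst turnover) with retention of the E geometry, so the quaternary centre forms with overall retention (double inversion) and the chlorovinyl group ends trans to the adjacent bromine; the closest known reaction types are the Lewis-acid-mediated ipso-substitution of vinyl- and allylsilanes by tertiary carbocations (Friedel–Crafts / Hosomi–Sakurai type) and the stereoretentive solvolysis of trans-β-bromo esters through bromonium ions, which have not been combined to make an all-carbon quaternary stereocentre.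

**Compound list**

1 | m-xylene (1,3-dimethylbenzene) | Cc1cccc(C)c1 | starting material
2 | 1,5-dimethylcyclohexa-1,4-diene | CC1=CCC=C(C)C1 | intermediate
3 | (1S,6R)-1,3-dimethyl-7-oxabicyclo[4.1.0]hept-3-ene | CC1=CC[C@H]2O[C@@]2(C)C1 | intermediate
4 | lithium (1S,6S)-6-bromo-1,3-dimethylcyclohex-3-en-1-olate | CC1=CC[C@H](Br)[C@@](C)([O-])C1.[Li+] | intermediate
5 | (1S,6S)-6-bromo-1,3-dimethylcyclohex-3-en-1-yl 2,2,2-trifluoroacetate | CC1=CC[C@H](Br)[C@@](C)(OC(=O)C(F)(F)F)C1 | intermediate
6 | (1S,2S,4S,5S)-2,4-dibromo-5-chloro-1,5-dimethylcyclohexyl 2,2,2-trifluoroacetate | C[C@]1(Cl)C[C@](C)(OC(=O)C(F)(F)F)[C@@H](Br)C[C@@H]1Br | intermediate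
7 | ethynyltrimethylsilane | C#C[Si](C)(C)C | starting material
8 | chlorobis(cyclopentadienyl)[(E)-2-(trimethylsilyl)ethenyl]zirconium | C[Si](C)(C)/C=C/[Zr](Cl)(C1C=CC=C1)C1C=CC=C1 | intermediate
9 | (E)-(2-chloroethenyl)trimethylsilane | C[Si](C)(C)/C=C/Cl | intermediate
10 | (1R,3S,4S,6S)-4-bromo-3-chloro-1,3-dimethyl-7-bromoniabicyclo[4.1.0]heptane trifluoromethanesulfonate (bromine bridging on the face opposite to the departed ester oxygen) | C[C@]1(Cl)C[C@@]2(C)[Br+][C@H]2C[C@@H]1Br.[O-]S(=O)(=O)C(F)(F)F | intermediate
11 | (1S,2S,4S,5R)-2,4-dibromo-1-chloro-5-[(E)-2-chloroethenyl]-1,5-dimethylcyclohexane | C[C@]1(Cl)C[C@](C)(/C=C/Cl)[C@@H](Br)C[C@@H]1Br | target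

**Step count**

Total steps: 6. Longest linear sequence: 5 (m-xylene to 11 through steps 1, 2, 3, 4 and 6); step 5 is a one-step side branch.

**Steps most likely to fail**

Step 6 (the proposed new step). The chlorovinylsilane is a weak π-nucleophile, so the bromonium ion may instead lose a proton to an allylic bromide, be opened at its secondary carbon, or the second tertiary centre may ionise. The fallback uses the known coupling of tertiary alkyl chlorides with alkynylalanes followed by hydrozirconation–chlorination; it sets out from 6 and comes back at 11. TiCl4 in CH2Cl2 at −78 °C exchanges the tertiary trifluoroacetate for chloride with retention to give the C2-symmetric tetrahalide (1S,3S,4S,6S)-4,6-dibromo-1,3-dichloro-1,3-dimethylcyclohexane F1, whose two tertiary chlorides are homotopic. A deficit of (Me3SiC≡C)3Al in (CH2Cl)2 at 0 °C replaces one of them through the ion pair to give {[(1R,2S,4S,5S)-2,4-dibromo-5-chloro-1,5-dimethylcyclohexyl]ethynyl}trimethylsilane F2, and unreacted F1 is recycled. K2CO3 in MeOH removes silicon to give (1S,2S,4S,5R)-2,4-dibromo-1-chloro-5-ethynyl-1,5-dimethylcyclohexane F3. Cp2Zr(H)Cl in THF followed by N-chlorosuccinimide then gives 11.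

Step 4. The facial selectivity of the BrCl addition rests on conformational arguments only and may be modest, giving the diastereomer with Cl and Br on the exchanged faces. The fallback makes this pair of centres reagent-controlled through C–O bonds; it sets out from 3 and comes back at 6. A second epoxidation of 3 with the same ketone and Oxone (2KHSO5·KHSO4·K2SO4), which is matched for the opposite ring face, gives the C2-symmetric trans-bis-epoxide (1S,3S,5R,7R)-1,3-dimethyl-4,8-dioxatricyclo[5.1.0.0^3,5]octane F4. Excess Li2NiBr4 in THF opens both oxiranes at the secondary carbons to give (1S,3S,4S,6S)-4,6-dibromo-1,3-dimethylcyclohexane-1,3-diol F5. One equivalent of (CF3CO)2O with pyridine in CH2Cl2 at −40 °C acylates one of the two homotopic hydroxyl groups to give (1S,2S,4S,5S)-2,4-dibromo-5-hydroxy-1,5-dimethylcyclohexyl 2,2,2-trifluoroacetate F6, and the diol is recycled. SOCl2 in CH2Cl2 at 0 °C then replaces the remaining tertiary hydroxyl by chloride with retention (bromine participation) to give 6.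

Step 2. The ee for a methyl-substituted ring alkene, the facial sense and the mono- versus bis-epoxidation ratio are uncertain, and 2 and 3 are volatile. The fallback replaces asymmetric catalysis by resolution; it sets out from 2 and comes back at 5. One equivalent of N-bromosuccinimide in aqueous acetone at 0 °C gives racemic trans-6-bromo-1,3-dimethylcyclohex-3-en-1-ol F7 (anti, Markovnikov bromohydrin). Preparative chromatography on a chiral stationary phase (supercritical CO2/MeOH) gives (1S,6S)-6-bromo-1,3-dimethylcyclohex-3-en-1-ol F8. (CF3CO)2O and pyridine in CH2Cl2 at 0 °C then give 5.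

**Further compounds**

F1 | step 6 | (1S,3S,4S,6S)-4,6-dibromo-1,3-dichloro-1,3-dimethylcyclohexane | C[C@]1(Cl)C[C@](C)(Cl)[C@@H](Br)C[C@@H]1Br
F2 | step 6 | {[(1R,2S,4S,5S)-2,4-dibromo-5-chloro-1,5-dimethylcyclohexyl]ethynyl}trimethylsilane | C[C@]1(Cl)C[C@](C)(C#C[Si](C)(C)C)[C@@H](Br)C[C@@H]1Br
F3 | step 6 | (1S,2S,4S,5R)-2,4-dibromo-1-chloro-5-ethynyl-1,5-dimethylcyclohexane | C[C@]1(Cl)C[C@](C)(C#C)[C@@H](Br)C[C@@H]1Br
F4 | step 4 | (1S,3S,5R,7R)-1,3-dimethyl-4,8-dioxatricyclo[5.1.0.0^3,5]octane | C[C@]12C[C@]3(C)O[C@@H]3C[C@H]1O2
F5 | step 4 | (1S,3S,4S,6S)-4,6-dibromo-1,3-dimethylcyclohexane-1,3-diol | C[C@]1(O)C[C@](C)(O)[C@@H](Br)C[C@@H]1Br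
F6 | step 4 | (1S,2S,4S,5S)-2,4-dibromo-5-hydroxy-1,5-dimethylcyclohexyl 2,2,2-trifluoroacetate | C[C@]1(O)C[C@](C)(OC(=O)C(F)(F)F)[C@@H](Br)C[C@@H]1Br
F7 | step 2 | racemic trans-6-bromo-1,3-dimethylcyclohex-3-en-1-ol (1S,6S and 1R,6R) | CC1=CC[C@H](Br)[C@@](C)(O)C1.CC1=CC[C@@H](Br)[C@](C)(O)C1
F8 | step 2 | (1S,6S)-6-bromo-1,3-dimethylcyclohex-3-en-1-ol | CC1=CC[C@H](Br)[C@@](C)(O)C1
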